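## Retrosynthetic overview

1. The (E)-propenyl group on C5 is attached last, by Suzuki–Miyaura coupling of a 5-chloro-2,3-dihydrobenzofuran with (E)-prop-1-enylboronic acid.
2. The dihydrofuran ring is the only ring made. It is closed late (O1–C2) by acid-mediated SN1 cyclisation of a 1-aryl-2-(2-hydroxyaryl)propan-1-ol, trans under thermodynamic control. Rings A and B both come from catechol.
3. Key step: a palladium-catalysed, enantioselective three-component (conjunctive) coupling. The ring B aryl shifts 1,2 from boron to carbon in a propenyl borate (makes C2–aryl), reductive elimination makes C3–C3a, and the ligand sets C3.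
4. Ring A partner: 2-bromo-4-chloro-6-methoxyphenol (catechol: mono-methylation, para-chlorination, ortho-bromination), its OH masked in the flask as a boryl ether.
5. Ring B partner: 5-bromo-1,2-dimethoxy-3-(methoxymethoxy)benzene (catechol: dimethylation, ortho-lithiation/hydroxylation, MOM protection, meta C–H borylation/bromination).

Assumption: (Rp,Rp)-MandyPhos is taken to give the (1S,2S) alcohol of step 9; if the sense of induction is the opposite, the (Sp,Sp) ligand is used.

Abbreviations: mac-H2 = cis-1,2-dimethyl-1,2-dihydroacenaphthylene-1,2-diol (one step from acenaphthenequinone and MeMgBr); B(mac) = its cyclic boronic ester; Bpin = pinacol boronic ester; MOM = methoxymethyl.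

## Route

Step 1
Reactants: 1 catechol (benzene-1,2-diol)
Product: 2 guaiacol (2-methoxyphenol)
Conditions: MeI (1.0 equiv), K2CO3 (1.0 equiv), acetone, reflux
Reagents that add atoms: iodomethane, CI
Why: Williamson ether synthesis; one equivalent of MeI monomethylates the two equivalent OH groups statistically, and the phenolic product is separated from veratrole and catechol by extraction and distillation.

Step 2
Reactants: 2 guaiacol
Product: 3 4-chloro-2-methoxyphenol
Conditions: SO2Cl2 (1.05 equiv), CH2Cl2, 0 °C to rt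
Reagents that add atoms: sulfuryl chloride, O=S(=O)(Cl)Cl
Why: Electrophilic aromatic chlorination; the free OH is the strongest director and chlorine enters para to it.

Step 3
Reactants: 3 4-chloro-2-methoxyphenol
Product: 4 2-bromo-4-chloro-6-methoxyphenol
Conditions: NBS (1.05 equiv), MeCN, 0 °C to rt
Reagents that add atoms: N-bromosuccinimide, O=C1CCC(=O)N1Br
Why: Electrophilic aromatic bromination; with the para position blocked, NBS brominates the one remaining position ortho to OH.

Step 4
Reactants: 1 catechol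
Product: 5 veratrole (1,2-dimethoxybenzene)
Conditions: MeI (2.5 equiv), K2CO3 (3 equiv), acetone, reflux
Reagents that add atoms: iodomethane, CI
Why: Double Williamson ether synthesis with excess MeI.

Step 5
Reactants: 5 veratrole
Product: 8 2,3-dimethoxyphenol, via 2,3-dimethoxyphenyllithium 6 (not isolated), via lithium trimethoxy(2,3-dimethoxyphenyl)borate 7 (not isolated)
Conditions: n-BuLi, TMEDA, Et2O, 0 °C to rt; B(OMe)3, −78 °C to rt; AcOH, 30% H2O2, 0 °C to rt
Reagents that add atoms: hydrogen peroxide, OO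
Why: Directed ortho-metalation (the methoxy group directs lithiation to C3), borate formation and peroxide oxidation of C–B to C–OH, a standard one-pot phenol synthesis.

Step 6
Reactants: 8 2,3-dimethoxyphenol
Product: 9 1,2-dimethoxy-3-(methoxymethoxy)benzene
Conditions: MOMCl (1.3 equiv), K2CO3 (2 equiv), acetone, 0 °C to rt
Reagents that add atoms: chloromethyl methyl ether, COCCl
Why: Williamson-type O-alkylation that installs the MOM acetal as an acid-labile protecting group.

Step 7
Reactants: 9 1,2-dimethoxy-3-(methoxymethoxy)benzene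
Product: 11 5-bromo-1,2-dimethoxy-3-(methoxymethoxy)benzene, via aryl pinacol boronate 10 (not isolated)
Conditions: [Ir(OMe)(cod)]2 (1 mol%), dtbpy (2 mol%), B2pin2 (0.6 equiv), THF, 80 °C; then CuBr2 (3 equiv), MeOH/H2O 1:1, 80 °C
Reagents that add atoms: copper dibromide, [Cu+2].[Br-].[Br-]
Why: Sterically controlled iridium-catalysed C–H borylation at C5 (the only C–H without an ortho substituent), then copper-mediated bromodeboronation in the same pot, a known one-pot meta-bromination.

Step 8
Reactants: 12 (E)-prop-1-enylboronic acid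
Product: 13 (E)-prop-1-enylboronic acid mac ester
Conditions: mac-H2 (1.0 equiv), MgSO4, CH2Cl2, rt
Reagents that add atoms: mac-H2 (cis-1,2-dimethyl-1,2-dihydroacenaphthylene-1,2-diol), O[C@@]1(C)c2cccc3cccc(c23)[C@@]1(C)O
Why: Condensation of a boronic acid with a cis-1,2-diol to the cyclic boronic ester; the E alkene is untouched.

Step 9
Reactants: 4 2-bromo-4-chloro-6-methoxyphenol, 11 5-bromo-1,2-dimethoxy-3-(methoxymethoxy)benzene, 13 (E)-prop-1-enylboronic acid mac ester
Product: 18 (1S,2S)-2-(5-chloro-2-hydroxy-3-methoxyphenyl)-1-[3,4-dimethoxy-5-(methoxymethoxy)phenyl]propan-1-ol, via O-boryl aryl bromide 14 (not isolated), via aryllithium 15 (not isolated), via lithium alkenyl(aryl)borate 16 (not isolated), via secondary alkyl boronate 17 (not isolated)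
Conditions: 4, HBpin (1.05 equiv), THF, rt, then evaporation; 11, t-BuLi (2.0 equiv), Et2O, −78 °C, then 13, −78 °C to rt; both solutions added to Pd(OAc)2 (2 mol%), (Rp,Rp)-MandyPhos (2.4 mol%), NaOTf (2 equiv), THF, 60 °C; then 3 M NaOH, 30% H2O2, 0 °C to rt
Reagents that add atoms: hydrogen peroxide, OO
Why: Proposed new method: a palladium-induced 1,2-metallate shift (conjunctive cross-coupling) in which zerovalent palladium inserts into the C–Br bond of 14 (not C–Cl), NaOTf removes bromide, the cationic aryl-palladium binds the alkene of borate 16, the ring B aryl shifts from boron to the α-carbon anti to palladium and C–C reductive elimination gives 17 by anti addition across the E alkene, the ligand choosing the alkene face so that C2 of the propyl chain (the later C3) is R (S in 18, as the CIP priorities change) and C1 follows as S, after which stereoretentive peroxide oxidation gives 18; the new element is the use of a β-methyl B(mac) borate carrying a tri-oxygenated migrating aryl together with an aryl bromide whose ortho phenol is masked only as a traceless O-Bpin ester (neutral, non-acidic, cleaved in the oxidative work-up), the closest known reactions being the enantioselective conjunctive coupling of β-substituted alkenyl B(mac) ate complexes with protected aryl electrophiles and the use of O-Bpin as traceless phenol protection in iridium-catalysed C–H borylation.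

Step 10
Reactants: 18 (1S,2S)-2-(5-chloro-2-hydroxy-3-methoxyphenyl)-1-[3,4-dimethoxy-5-(methoxymethoxy)phenyl]propan-1-ol
Product: 20 5-[(2S,3S)-5-chloro-7-methoxy-3-methyl-2,3-dihydro-1-benzofuran-2-yl]-2,3-dimethoxyphenol, via MOM-protected dihydrobenzofuran 19 (not isolated)
Conditions: HCl (0.5 M in MeOH), rt to 40 °C
Reagents that add atoms: none
Why: Acid-catalysed SN1 cycloetherification in which the benzylic alcohol ionises to a cation stabilised by the 4-methoxyaryl group and is captured by the ortho phenol, C2 being set trans to the C3 methyl (2S) under thermodynamic control because the ring reopens reversibly while C3 is untouched, and the MOM acetal is removed by methanolysis in the same pot.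

Step 11
Reactants: 20 5-[(2S,3S)-5-chloro-7-methoxy-3-methyl-2,3-dihydro-1-benzofuran-2-yl]-2,3-dimethoxyphenol, 12 (E)-prop-1-enylboronic acid
Product: 21 5-[(2S,3S)-7-methoxy-3-methyl-5-[(E)-prop-1-enyl]-2,3-dihydro-1-benzofuran-2-yl]-2,3-dimethoxyphenol
Conditions: 12 (2 equiv), Pd(OAc)2 (3 mol%), SPhos (6 mol%), K3PO4 (3 equiv), toluene/H2O 10:1, 90 °C
Reagents that add atoms: none
Why: Suzuki–Miyaura coupling; the electron-rich SPhos ligand allows oxidative addition into the aryl chloride, the E geometry of the alkenylboronic acid is retained and no stereocentre is touched.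

## Compound list

1 | catechol (benzene-1,2-diol) | Oc1ccccc1O | starting material
2 | guaiacol (2-methoxyphenol) | COc1ccccc1O | intermediate
3 | 4-chloro-2-methoxyphenol | COc1cc(Cl)ccc1O | intermediate
4 | 2-bromo-4-chloro-6-methoxyphenol | COc1cc(Cl)cc(Br)c1O | intermediate
5 | veratrole (1,2-dimethoxybenzene) | COc1ccccc1OC | intermediate
6 | 2,3-dimethoxyphenyllithium | [Li]c1cccc(OC)c1OC | intermediate
7 | lithium trimethoxy(2,3-dimethoxyphenyl)borate | [Li+].CO[B-](OC)(OC)c1cccc(OC)c1OC | intermediate
8 | 2,3-dimethoxyphenol | COc1cccc(O)c1OC | intermediate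
9 | 1,2-dimethoxy-3-(methoxymethoxy)benzene | COCOc1cccc(OC)c1OC | intermediate
10 | 2-[3,4-dimethoxy-5-(methoxymethoxy)phenyl]-4,4,5,5-tetramethyl-1,3,2-dioxaborolane | COCOc1cc(B2OC(C)(C)C(C)(C)O2)cc(OC)c1OC | intermediate
11 | 5-bromo-1,2-dimethoxy-3-(methoxymethoxy)benzene | COCOc1cc(Br)cc(OC)c1OC | intermediate
12 | (E)-prop-1-enylboronic acid | C/C=C/B(O)O | starting material
13 | (E)-prop-1-enylboronic acid mac ester (cyclic boronate of the meso cis-diol mac-H2) | C/C=C/B1O[C@@]2(C)c3cccc4cccc(c34)[C@@]2(C)O1 | intermediate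
14 | 2-(2-bromo-4-chloro-6-methoxyphenoxy)-4,4,5,5-tetramethyl-1,3,2-dioxaborolane | COc1cc(Cl)cc(Br)c1OB1OC(C)(C)C(C)(C)O1 | intermediate
15 | [3,4-dimethoxy-5-(methoxymethoxy)phenyl]lithium | [Li]c1cc(OC)c(OC)c(OCOC)c1 | intermediate
16 | lithium [3,4-dimethoxy-5-(methoxymethoxy)phenyl][(E)-prop-1-enyl]borate of mac-H2 (ate complex, mixture at boron) | [Li+].C/C=C/[B-]1(c2cc(OC)c(OC)c(OCOC)c2)O[C@@]2(C)c3cccc4cccc(c34)[C@@]2(C)O1 | intermediate
17 | B(mac) ester of [(1S,2R)-2-[5-chloro-3-methoxy-2-(pinacolatoboryloxy)phenyl]-1-[3,4-dimethoxy-5-(methoxymethoxy)phenyl]propyl]boronic acid | C[C@@H](c1cc(Cl)cc(OC)c1OB1OC(C)(C)C(C)(C)O1)[C@H](B1O[C@@]2(C)c3cccc4cccc(c34)[C@@]2(C)O1)c1cc(OC)c(OC)c(OCOC)c1 | intermediate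
18 | (1S,2S)-2-(5-chloro-2-hydroxy-3-methoxyphenyl)-1-[3,4-dimethoxy-5-(methoxymethoxy)phenyl]propan-1-ol | C[C@@H](c1cc(Cl)cc(OC)c1O)[C@H](O)c1cc(OC)c(OC)c(OCOC)c1 | intermediate
19 | (2S,3S)-5-chloro-2-[3,4-dimethoxy-5-(methoxymethoxy)phenyl]-7-methoxy-3-methyl-2,3-dihydro-1-benzofuran | Clc1cc(OC)c2c(c1)[C@H](C)[C@@H](c1cc(OCOC)c(OC)c(OC)c1)O2 | intermediate
20 | 5-[(2S,3S)-5-chloro-7-methoxy-3-methyl-2,3-dihydro-1-benzofuran-2-yl]-2,3-dimethoxyphenol | Clc1cc(OC)c2c(c1)[C@H](C)[C@@H](c1cc(O)c(OC)c(OC)c1)O2 | intermediate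
21 | 5-[(2S,3S)-7-methoxy-3-methyl-5-[(E)-prop-1-enyl]-2,3-dihydro-1-benzofuran-2-yl]-2,3-dimethoxyphenol (CNP0299956.1, trans) | C/C=C/c1cc(OC)c2c(c1)[C@H](C)[C@@H](c1cc(O)c(OC)c(OC)c1)O2 | target

## Step count and risks

Total step count: 11. Longest linear sequence: 7 steps (steps 4, 5, 6, 7, 9, 10, 11).

The three steps most likely to fail:

**Step 9 (the proposed new step).** Possible failures are ligand scrambling between the O-boryl ether and the borate, slow oxidative addition next to the O-Bpin group, direct Suzuki-type transfer of the propenyl group, or a low enantiomer ratio. The fallback uses known chemistry, sets out from 4 (and borate 16) and comes back at 20. 4 is converted with MOMCl and K2CO3 into the isolable MOM ether 1-bromo-5-chloro-3-methoxy-2-(methoxymethoxy)benzene F1. F1 is coupled with 16 under Pd(OAc)2/(Rp,Rp)-MandyPhos/NaOTf, the conjunctive coupling in its established form with a conventionally protected aryl halide, to give the B(mac) ester of [(1S,2R)-2-[5-chloro-3-methoxy-2-(methoxymethoxy)phenyl]-1-[3,4-dimethoxy-5-(methoxymethoxy)phenyl]propyl]boronic acid F2. NaOH/H2O2 oxidises F2 to (1S,2S)-2-[5-chloro-3-methoxy-2-(methoxymethoxy)phenyl]-1-[3,4-dimethoxy-5-(methoxymethoxy)phenyl]propan-1-ol F3. Under the conditions of step 10, F3 loses both MOM groups and cyclises to 20.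

**Step 10.** Possible failures are a cis/trans mixture, partial loss of configuration at C3 through reversible E1 elimination from the benzylic cation, or cation-derived oligomers. The fallback replaces the SN1 closure by a stereospecific SN2 closure; it sets out from 14 and 15 and comes back at 19. Bought (Z)-prop-1-enylboronic acid is condensed with mac-H2 to (Z)-prop-1-enylboronic acid mac ester F4. Addition of 15 gives the lithium (Z)-alkenyl(aryl)borate F5. Conjunctive coupling with 14 using MandyPhos (ligand enantiomer chosen for the 2R boronate; anti addition across the Z alkene) gives the (1R,2R) secondary boronate F6, the C1 epimer of 17, and oxidation gives (1R,2S)-2-(5-chloro-2-hydroxy-3-methoxyphenyl)-1-[3,4-dimethoxy-5-(methoxymethoxy)phenyl]propan-1-ol F7. Intramolecular Mitsunobu etherification of F7 (PPh3, DIAD, THF, 0 °C) closes the ring with inversion at C1 and gives 19 directly as the trans (2S,3S) isomer. 19 is then isolated and its MOM group removed with dilute HCl in MeOH at rt to give 20.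

**Step 11.** Possible failures are sluggish oxidative addition into the electron-rich aryl chloride and protodeboronation or oligomerisation of the alkenylboronic acid. The fallback reverses the polarity; it sets out from 20 and comes back at 21. Miyaura borylation of 20 (B2pin2, Pd2(dba)3, XPhos, KOAc, dioxane, 100 °C) gives 5-[(2S,3S)-7-methoxy-3-methyl-5-(4,4,5,5-tetramethyl-1,3,2-dioxaborolan-2-yl)-2,3-dihydro-1-benzofuran-2-yl]-2,3-dimethoxyphenol F8. Suzuki–Miyaura coupling of F8 with bought (E)-1-bromopropene (Pd(PPh3)4, K2CO3, dioxane/H2O, 60 °C, sealed vessel) gives 21.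

## Further compounds

F1 | step 9 | 1-bromo-5-chloro-3-methoxy-2-(methoxymethoxy)benzene | COCOc1c(Br)cc(Cl)cc1OC
F2 | step 9 | B(mac) ester of [(1S,2R)-2-[5-chloro-3-methoxy-2-(methoxymethoxy)phenyl]-1-[3,4-dimethoxy-5-(methoxymethoxy)phenyl]propyl]boronic acid | C[C@@H](c1cc(Cl)cc(OC)c1OCOC)[C@H](B1O[C@@]2(C)c3cccc4cccc(c34)[C@@]2(C)O1)c1cc(OC)c(OC)c(OCOC)c1
F3 | step 9 | (1S,2S)-2-[5-chloro-3-methoxy-2-(methoxymethoxy)phenyl]-1-[3,4-dimethoxy-5-(methoxymethoxy)phenyl]propan-1-ol | C[C@@H](c1cc(Cl)cc(OC)c1OCOC)[C@H](O)c1cc(OC)c(OC)c(OCOC)c1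
F4 | step 10 | (Z)-prop-1-enylboronic acid mac ester | C/C=C\B1O[C@@]2(C)c3cccc4cccc(c34)[C@@]2(C)O1
F5 | step 10 | lithium [3,4-dimethoxy-5-(methoxymethoxy)phenyl][(Z)-prop-1-enyl]borate of mac-H2 | [Li+].C/C=C\[B-]1(c2cc(OC)c(OC)c(OCOC)c2)O[C@@]2(C)c3cccc4cccc(c34)[C@@]2(C)O1
F6 | step 10 | B(mac) ester of [(1R,2R)-2-[5-chloro-3-methoxy-2-(pinacolatoboryloxy)phenyl]-1-[3,4-dimethoxy-5-(methoxymethoxy)phenyl]propyl]boronic acid | C[C@@H](c1cc(Cl)cc(OC)c1OB1OC(C)(C)C(C)(C)O1)[C@@H](B1O[C@@]2(C)c3cccc4cccc(c34)[C@@]2(C)O1)c1cc(OC)c(OC)c(OCOC)c1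
F7 | step 10 | (1R,2S)-2-(5-chloro-2-hydroxy-3-methoxyphenyl)-1-[3,4-dimethoxy-5-(methoxymethoxy)phenyl]propan-1-ol | C[C@@H](c1cc(Cl)cc(OC)c1O)[C@@H](O)c1cc(OC)c(OC)c(OCOC)c1
F8 | step 11 | 5-[(2S,3S)-7-methoxy-3-methyl-5-(4,4,5,5-tetramethyl-1,3,2-dioxaborolan-2-yl)-2,3-dihydro-1-benzofuran-2-yl]-2,3-dimethoxyphenol | CC1(C)OB(OC1(C)C)c1cc(OC)c2c(c1)[C@H](C)[C@@H](c1cc(O)c(OC)c(OC)c1)O2
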